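**Retrosynthetic overview**
1. Side chain numbered C1 (OCH2) to C8. The last disconnection is the aryl ether O–C1 bond: Mitsunobu coupling of 7-hydroxy-8-methoxycoumarin with the primary hydroxyl of a C10 epoxy diol.
2. The strategy rests on one feature: C1, C2, C3, C4, C5 and the C5 oxygen are the six ring atoms of a 4-methyl-6-(2-methylprop-1-enyl)-5,6-dihydropyran-2-one. That ring holds C2=C3 in the cis (neryl-type) geometry, makes C2=C3 the only electron-poor alkene, and lets the C5 stereocentre screen one face.
3. The lactone is cut at C4–C5 and at O–C1 into two C5 units, the silyl dienolate of ethyl 3-methylbut-2-enoate and 3-methylbut-2-enal, joined by a copper-catalysed enantioselective vinylogous aldol–lactonisation.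
4. Ring order: δ-lactone first, epoxide fused onto it, lactone opened by reduction; the coumarin pyranone is made separately by Pechmann condensation and the halves are joined last.

Key step: step 2

Assumption: the sense of induction of the Tol-BINAP–copper catalyst with this aldehyde is treated as open. The ligand antipode that gives the (S)-lactone is fixed in a pilot run (Mosher ester analysis after ring opening, ee by chiral HPLC), and the route is written for that antipode.

**Step 1**
Reactants: 1 ethyl 3-methylbut-2-enoate
Product: 2 (1Z)-1-ethoxy-3-methyl-1-(trimethylsilyloxy)buta-1,3-diene (the other ketene acetal geometry is equally usable)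
Conditions: LDA, THF, −78 °C; Me3SiCl, −78 °C to rt; distillation
Reagents that add atoms: chlorotrimethylsilane, C[Si](C)(C)Cl
Why: LDA removes a γ-hydrogen of the enoate to give the extended lithium dienolate, which Me3SiCl traps on oxygen as the silyl ketene acetal (silyl dienolate formation).

**Step 2**
Reactants: 2 (1Z)-1-ethoxy-3-methyl-1-(trimethylsilyloxy)buta-1,3-diene; 3 3-methylbut-2-enal
Product: 5 (6S)-4-methyl-6-(2-methylprop-1-en-1-yl)-5,6-dihydro-2H-pyran-2-one, via copper aldolate 4 (not isolated)
Conditions: Cu(OTf)2 (10 mol %), Tol-BINAP (11 mol %), Bu4N[Ph3SiF2] (20 mol %), THF, 0 °C to rt; no strong base at any point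
Reagents that add atoms: none
Why: The Cu(OTf)2/Tol-BINAP complex is converted by Bu4N[Ph3SiF2] and 2 into a ligated dienolate of monovalent copper, and its terminal CH2 (future C4) attacks the carbonyl carbon of 3 (future C5) to give aldolate 4. The closest known reaction type is the copper fluoride–bisphosphine catalysed enantioselective vinylogous Mukaiyama aldol reaction of senecioate-derived silyl dienolates, which is known to run on to 4-methyl-5,6-dihydropyran-2-ones. The δ-lactone closes by 6-exo-trig attack of the C5 alkoxide on the ester carbonyl C1, and the expelled ethoxide takes the silyl group of the next molecule of 2, which turns the catalyst over. The C5 stereocentre is set by the Tol-BINAP ligand on copper, which selects one enantioface of the aldehyde. The step needs γ- rather than α-attack, secured by the unhindered CH2 terminus of the copper dienolate, and 1,2- rather than 1,4-addition, secured by the β,β-dimethyl substitution of 3, which also has no sp3 α-hydrogen for self-condensation. Only the aldolate with C1 and C4 cis on C2=C3 can cyclise, so the lactone formed has that geometry locked in its ring.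

**Step 3**
Reactants: 5 (6S)-4-methyl-6-(2-methylprop-1-en-1-yl)-5,6-dihydro-2H-pyran-2-one
Product: 6 (1R,4S,6R)-6-methyl-4-(2-methylprop-1-en-1-yl)-3,7-dioxabicyclo[4.1.0]heptan-2-one (epoxide oxygen trans to the 2-methylprop-1-enyl group)
Conditions: 30% aq H2O2, NaOH (cat.), MeOH, 0 °C; then aq citric acid to pH 4, 0 °C, brief
Reagents that add atoms: hydrogen peroxide, OO
Why: In this Weitz–Scheffer nucleophilic epoxidation hydroperoxide adds in conjugate fashion to the ring enoate only (the electron-rich side-chain alkene does not react), on the ring face away from the pseudoequatorial C6 substituent, and the enolate closes on the O–O bond on that same face, so both epoxide centres are set trans to the 2-methylprop-1-enyl group by relay from C6.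

**Step 4**
Reactants: 6 (1R,4S,6R)-6-methyl-4-(2-methylprop-1-en-1-yl)-3,7-dioxabicyclo[4.1.0]heptan-2-one
Product: 8 [(2S,3R)-3-[(2S)-2-hydroxy-4-methylpent-3-en-1-yl]-3-methyloxiran-2-yl]methanol, via epoxy aldehyde 7 (not isolated)
Conditions: NaBH4, EtOH, 0 °C; pH 7 phosphate buffer work-up
Reagents that add atoms: none
Why: Borohydride reduction of a lactone carbonyl activated by the α-oxygen of the epoxide passes through hydroxy aldehyde 7 and should stop at the primary alcohol, leaving the epoxide, the alkene and all three stereocentres untouched (lactone-to-diol reduction).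

**Step 5**
Reactants: 9 2-methoxybenzene-1,3-diol; 10 (S)-malic acid
Product: 12 7-hydroxy-8-methoxy-2H-chromen-2-one, via 3-oxopropanoic acid 11 (not isolated)
Conditions: conc. H2SO4, 100–110 °C; poured onto ice
Reagents that add atoms: none
Why: In this Pechmann condensation sulfuric acid decarbonylates malic acid to 3-oxopropanoic acid 11, whose aldehyde carbon bonds to the ring position ortho to one hydroxyl and para to the other before lactonisation onto the ortho hydroxyl, and the mirror symmetry of 9 makes the two reactive positions equivalent so only one regioisomer can form.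

**Step 6**
Reactants: 8 [(2S,3R)-3-[(2S)-2-hydroxy-4-methylpent-3-en-1-yl]-3-methyloxiran-2-yl]methanol; 12 7-hydroxy-8-methoxy-2H-chromen-2-one
Product: 13 7-{[(2S,3R)-3-[(2S)-2-hydroxy-4-methylpent-3-en-1-yl]-3-methyloxiran-2-yl]methoxy}-8-methoxy-2H-chromen-2-one
Conditions: PPh3 (1.2 equiv), 12 (1.2 equiv), THF, 0 °C; diisopropyl azodicarboxylate (1.2 equiv) added last, 0 °C to rt
Reagents that add atoms: none
Why: In this Mitsunobu etherification the acidic phenol 12 protonates the betaine and its phenoxide displaces the oxyphosphonium formed at the less hindered primary hydroxyl by SN2 at a CH2 carbon, so no stereocentre is involved and the secondary allylic alcohol should stay free.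

**Compound list**
1 | ethyl 3-methylbut-2-enoate | CCOC(=O)C=C(C)C | starting material
2 | (1Z)-1-ethoxy-3-methyl-1-(trimethylsilyloxy)buta-1,3-diene | CCO/C(O[Si](C)(C)C)=C/C(C)=C | intermediate
3 | 3-methylbut-2-enal | CC(C)=CC=O | starting material
4 | copper alkoxide (monovalent copper, Tol-BINAP ligand not drawn) of ethyl (2Z,5S)-5-hydroxy-3,7-dimethylocta-2,6-dienoate | CCOC(=O)/C=C(/C)C[C@H](O[Cu])C=C(C)C | intermediate
5 | (6S)-4-methyl-6-(2-methylprop-1-en-1-yl)-5,6-dihydro-2H-pyran-2-one | CC1=CC(=O)O[C@H](C=C(C)C)C1 | intermediate
6 | (1R,4S,6R)-6-methyl-4-(2-methylprop-1-en-1-yl)-3,7-dioxabicyclo[4.1.0]heptan-2-one | O=C1[C@@H]2O[C@]2(C)C[C@@H](C=C(C)C)O1 | intermediate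
7 | (2R,3R)-3-[(2S)-2-hydroxy-4-methylpent-3-en-1-yl]-3-methyloxirane-2-carbaldehyde | O=C[C@@H]1O[C@]1(C)C[C@H](O)C=C(C)C | intermediate
8 | [(2S,3R)-3-[(2S)-2-hydroxy-4-methylpent-3-en-1-yl]-3-methyloxiran-2-yl]methanol | OC[C@@H]1O[C@]1(C)C[C@H](O)C=C(C)C | intermediate
9 | 2-methoxybenzene-1,3-diol | COc1c(O)cccc1O | starting material
10 | (S)-malic acid (its stereocentre is lost) | O=C(O)C[C@H](O)C(=O)O | starting material
11 | 3-oxopropanoic acid | O=CCC(=O)O | intermediate
12 | 7-hydroxy-8-methoxy-2H-chromen-2-one | COc1c(O)ccc2ccc(=O)oc12 | intermediate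
13 | 7-{[(2S,3R)-3-[(2S)-2-hydroxy-4-methylpent-3-en-1-yl]-3-methyloxiran-2-yl]methoxy}-8-methoxy-2H-chromen-2-one | COc1c(OC[C@@H]2O[C@]2(C)C[C@H](O)C=C(C)C)ccc2ccc(=O)oc12 | target

**Step count**
Total: 6 steps. Longest linear sequence: 5 steps (steps 1, 2, 3, 4, 6); step 5 is the side branch.

**Steps most likely to fail**

Step 2. The aldolate may form with the (2E) geometry, or be silylated before it acylates, so that open-chain aldol accumulates instead of lactone. The enantioface selectivity with this β,β-disubstituted enal may also be modest. The fallback sets out from 3 and comes back at 5. It changes the nucleophile to the dienolate for which this copper catalysis is best established, closes the ring without any dependence on alkene geometry, and brings in the C4 methyl afterwards.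
- 2,2,6-Trimethyl-4H-1,3-dioxin-4-one is converted (LDA, Me3SiCl, THF, −78 °C) into trimethyl[(2,2-dimethyl-6-methylidene-6H-1,3-dioxin-4-yl)oxy]silane F1.
- F1 and 3 under the same Cu(OTf)2/Tol-BINAP/Bu4N[Ph3SiF2] catalysis should give 2,2-dimethyl-6-[(2S)-4-methyl-2-(trimethylsilyloxy)pent-3-en-1-yl]-4H-1,3-dioxin-4-one F2.
- Mild acidic work-up frees 6-[(2S)-2-hydroxy-4-methylpent-3-en-1-yl]-2,2-dimethyl-4H-1,3-dioxin-4-one F3.
- Heating F3 in toluene expels acetone, and the acylketene is trapped by the hydroxyl to give (6S)-6-(2-methylprop-1-en-1-yl)oxane-2,4-dione F4.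
- O-Sulfonylation (Tf2O, Et3N, CH2Cl2, −78 °C) gives (6S)-6-(2-methylprop-1-en-1-yl)-2-oxo-5,6-dihydro-2H-pyran-4-yl trifluoromethanesulfonate F5.
- Addition–elimination with Me2CuLi (monovalent copper, THF, −78 °C) replaces the triflate by methyl and returns 5.

Step 3. Conjugate addition of hydroperoxide to the β,β-disubstituted enoate may be slow. Hydroxide-mediated lactone opening, or ring opening by γ-deprotonation and β-elimination, could then overtake epoxidation, and the C4 methyl could erode the facial preference. The fallback sets out from 5 and comes back at 8, bypassing 6 and step 4. It reverses the order of reduction and epoxidation and lets a reagent choose the face.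
- DIBAL-H (CH2Cl2, −78 to 0 °C) reduces 5 through the lactol (6S)-4-methyl-6-(2-methylprop-1-en-1-yl)-5,6-dihydro-2H-pyran-2-ol F6 to (2Z,5S)-3,7-dimethylocta-2,6-diene-1,5-diol F7, keeping the ring-derived Z geometry.
- Sharpless asymmetric epoxidation of the primary allylic alcohol of F7 (Ti(OiPr)4, L-(+)-diethyl tartrate, t-BuOOH, 4 Å sieves, CH2Cl2, −20 °C) should give 8. L-(+)-tartrate is the antipode that turns a neryl-type (Z) alcohol into the (2S,3R) epoxide.
- C6=C7 is also allylic to a hydroxyl, but it carries a methyl cis to the carbinol carbon, a pattern that is epoxidised slowly. One equivalent of oxidant and close monitoring are required.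

Step 6. The oxyphosphonium at C1 may be captured by the C5 hydroxyl, giving cyclodehydration to a tetrahydropyran through the same six atoms that made the lactone ring. The secondary allylic hydroxyl may also be activated and substituted. The fallback sets out from 8 and comes back at 13. It replaces the redox condensation by a two-stage Williamson ether synthesis.
- Selective sulfonylation of the primary hydroxyl (TsCl, Et3N, cat. DMAP, CH2Cl2, 0 °C) gives [(2S,3R)-3-[(2S)-2-hydroxy-4-methylpent-3-en-1-yl]-3-methyloxiran-2-yl]methyl 4-methylbenzenesulfonate F8.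
- The phenoxide of 12 (K2CO3, DMF, rt to 40 °C) displaces the sulfonate of F8 at the CH2 carbon to give 13. The base is too weak to deprotonate the secondary alcohol.

**Further compounds**
F1 | step 2 | trimethyl[(2,2-dimethyl-6-methylidene-6H-1,3-dioxin-4-yl)oxy]silane | C=C1C=C(O[Si](C)(C)C)OC(C)(C)O1
F2 | step 2 | 2,2-dimethyl-6-[(2S)-4-methyl-2-(trimethylsilyloxy)pent-3-en-1-yl]-4H-1,3-dioxin-4-one | CC(C)=C[C@@H](O[Si](C)(C)C)CC1=CC(=O)OC(C)(C)O1
F3 | step 2 | 6-[(2S)-2-hydroxy-4-methylpent-3-en-1-yl]-2,2-dimethyl-4H-1,3-dioxin-4-one | CC(C)=C[C@@H](O)CC1=CC(=O)OC(C)(C)O1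
F4 | step 2 | (6S)-6-(2-methylprop-1-en-1-yl)oxane-2,4-dione | O=C1CC(=O)O[C@H](C=C(C)C)C1
F5 | step 2 | (6S)-6-(2-methylprop-1-en-1-yl)-2-oxo-5,6-dihydro-2H-pyran-4-yl trifluoromethanesulfonate | O=C1C=C(OS(=O)(=O)C(F)(F)F)C[C@@H](C=C(C)C)O1
F6 | step 3 | (6S)-4-methyl-6-(2-methylprop-1-en-1-yl)-5,6-dihydro-2H-pyran-2-ol (both anomers) | CC1=CC(O)O[C@H](C=C(C)C)C1
F7 | step 3 | (2Z,5S)-3,7-dimethylocta-2,6-diene-1,5-diol | OC/C=C(/C)C[C@H](O)C=C(C)C
F8 | step 6 | [(2S,3R)-3-[(2S)-2-hydroxy-4-methylpent-3-en-1-yl]-3-methyloxiran-2-yl]methyl 4-methylbenzenesulfonate | Cc1ccc(cc1)S(=O)(=O)OC[C@@H]1O[C@]1(C)C[C@H](O)C=C(C)C
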